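**Retrosynthetic overview** (labdane numbering: C1–C10 decalin, C20 on C10, C11–C16 side chain, C17 on C8; α = face of H-5, β = face of C20)

1. The target is (13R)-20-acetoxy-2α-angeloyloxylabda-7,14-diene-3α,13-diol. Late steps: C2 angelate, C20 acetate, and the C7=C8 alkene from a C7 ketone (enol triflate, then reduction).
2. Enabling feature: ring B is a cyclohexene (C5–C6–C7–C8–C9–C10) whose C10 carries a carbonyl-level carbon (C20) and whose C7 can carry oxygen. This is an intramolecular Diels–Alder retron: 2-silyloxy diene C5=C6–C7(OTBS)=C8 plus the ester-activated (Z)-C9=C10 alkene, tethered by C1–C4, the future ring A.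
3. The triene comes from a Z-selective Horner–Wadsworth–Emmons reaction of a C10 phosphonate with the C9 aldehyde made from (R)-linalool (brings C13).
4. The tether comes from (R)-glyceraldehyde acetonide (C2) and a prenylboronate (C3, C4); C1 is alkylated with a phosphonoacetate and C5–C8 are added by cross-metathesis with ethyl vinyl ketone.
5. Ring order: no ring exists before step 12; rings A and B are formed together in that step, with C5, C9 and C10 set there.

Key step: step 12

Assumption: commercial (R)-(−)-linalool and (R)-glyceraldehyde acetonide are taken as enantiomerically pure, so that C13 and C2 are carried unchanged from the chiral pool.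

**Route**

Step 1
Reactants: 1 (R)-2,2-dimethyl-1,3-dioxolane-4-carbaldehyde; 2 3-methylbut-2-enylboronic acid pinacol ester
Product: 4 (S)-1-[(R)-2,2-dimethyl-1,3-dioxolan-4-yl]-2,2-dimethylbut-3-en-1-ol, via borate ester 3 (not isolated)
Conditions: CH2Cl2, 23 °C, 48 h; then aq. NaHCO3
Reagents that add atoms: none
Why: Allylboration through a closed chair transition state transfers the γ-carbon of the prenyl group (reverse prenylation, building the C4 quaternary carbon and the C5=C6 vinyl group), and the Z-γ-methyl group should enforce Felkin–Anh/Cornforth attack anti to the dioxolane C–O bond, setting C3 anti to C2; borate 3 is hydrolysed on work-up.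

Step 2
Reactants: 4 (S)-1-[(R)-2,2-dimethyl-1,3-dioxolan-4-yl]-2,2-dimethylbut-3-en-1-ol
Product: 5 (4R)-4-[(1S)-1-(4-methoxybenzyloxy)-2,2-dimethylbut-3-enyl]-2,2-dimethyl-1,3-dioxolane
Conditions: NaH, 4-methoxybenzyl chloride, Bu4NI (cat.), DMF, 0 → 23 °C
Reagents that add atoms: 4-methoxybenzyl chloride, COc1ccc(CCl)cc1
Why: Williamson ether synthesis on the sodium alkoxide puts an oxidatively removable group on the C3 oxygen, which must stay masked to the end.

Step 3
Reactants: 5 (4R)-4-[(1S)-1-(4-methoxybenzyloxy)-2,2-dimethylbut-3-enyl]-2,2-dimethyl-1,3-dioxolane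
Product: 6 (2R,3S)-3-(4-methoxybenzyloxy)-4,4-dimethylhex-5-ene-1,2-diol
Conditions: AcOH/H2O/THF (3:1:1), 45 °C
Reagents that add atoms: none
Why: Acid-catalysed hydrolysis of the terminal acetonide frees the C1/C2 diol while the benzylic ether and the alkene tolerate aqueous acetic acid.

Step 4
Reactants: 6 (2R,3S)-3-(4-methoxybenzyloxy)-4,4-dimethylhex-5-ene-1,2-diol
Product: 7 (2R,3S)-1,2-bis(tert-butyldimethylsilyloxy)-3-(4-methoxybenzyloxy)-4,4-dimethylhex-5-ene
Conditions: TBSOTf, 2,6-lutidine, CH2Cl2, −78 → 0 °C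
Reagents that add atoms: tert-butyldimethylsilyl trifluoromethanesulfonate, CC(C)(C)[Si](C)(C)OS(=O)(=O)C(F)(F)F
Why: Silylation with the silyl triflate covers both hydroxyls, including the hindered secondary C2 hydroxyl.

Step 5
Reactants: 7 (2R,3S)-1,2-bis(tert-butyldimethylsilyloxy)-3-(4-methoxybenzyloxy)-4,4-dimethylhex-5-ene
Product: 8 (2R,3S)-2-(tert-butyldimethylsilyloxy)-3-(4-methoxybenzyloxy)-4,4-dimethylhex-5-en-1-ol
Conditions: HF·pyridine, pyridine, THF, 0 °C
Reagents that add atoms: none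
Why: Selective desilylation: the primary silyl ether is cleaved much faster than the hindered secondary one, which leaves C1 free and C2 protected.

Step 6
Reactants: 8 (2R,3S)-2-(tert-butyldimethylsilyloxy)-3-(4-methoxybenzyloxy)-4,4-dimethylhex-5-en-1-ol; 9 ethyl 2-[bis(2-methylphenoxy)phosphoryl]acetate
Product: 11 ethyl (4R,5S)-2-[bis(2-methylphenoxy)phosphoryl]-4-(tert-butyldimethylsilyloxy)-5-(4-methoxybenzyloxy)-6,6-dimethyloct-7-enoate (mixture of C2 epimers), via primary triflate 10 (not isolated)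
Conditions: Tf2O, 2,6-lutidine, CH2Cl2, −78 °C; then NaH/9, THF–DMPU, −20 → 23 °C
Reagents that add atoms: trifluoromethanesulfonic anhydride, O=S(=O)(OS(=O)(=O)C(F)(F)F)C(F)(F)F (its triflyl group is carried only by intermediate 10)
Why: C-alkylation (malonate-type substitution) of the stabilised phosphonoacetate anion by a primary triflate, chosen because a β-silyloxy, β-branched iodide would react too slowly, forms the C1–C10 bond; the C2 oxygen is already silylated, so no γ-lactone can form.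

Step 7
Reactants: 11 ethyl (4R,5S)-2-[bis(2-methylphenoxy)phosphoryl]-4-(tert-butyldimethylsilyloxy)-5-(4-methoxybenzyloxy)-6,6-dimethyloct-7-enoate; 12 pent-1-en-3-one
Product: 13 ethyl (4R,5S,7E)-2-[bis(2-methylphenoxy)phosphoryl]-4-(tert-butyldimethylsilyloxy)-5-(4-methoxybenzyloxy)-6,6-dimethyl-9-oxoundec-7-enoate
Conditions: Hoveyda–Grubbs second-generation catalyst RuCl2(H2IMes)(=CH–C6H4-2-O-i-Pr) (10 mol %), 12 (5 equiv), CH2Cl2, 40 °C
Reagents that add atoms: none
Why: Olefin cross-metathesis of the non-dimerising neopentyl vinyl group with an electron-poor vinyl ketone should give the thermodynamically preferred E-enone (C5=C6, C7=O, C8, C17); it is run before the side chain is attached, whose vinyl group would compete.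

Step 8
Reactants: 13 ethyl (4R,5S,7E)-2-[bis(2-methylphenoxy)phosphoryl]-4-(tert-butyldimethylsilyloxy)-5-(4-methoxybenzyloxy)-6,6-dimethyl-9-oxoundec-7-enoate
Product: 14 ethyl (4R,5S,7E,9Z)-2-[bis(2-methylphenoxy)phosphoryl]-4,9-bis(tert-butyldimethylsilyloxy)-5-(4-methoxybenzyloxy)-6,6-dimethylundeca-7,9-dienoate
Conditions: TBSOTf, Et3N, CH2Cl2, −78 → 0 °C; Et3N-deactivated silica
Reagents that add atoms: tert-butyldimethylsilyl trifluoromethanesulfonate, CC(C)(C)[Si](C)(C)OS(=O)(=O)C(F)(F)F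
Why: Soft enolisation and O-silylation of the ethyl ketone (its only enolisable side is C8) should give the cross-conjugated (Z)-silyl dienol ether, and it removes the Michael-acceptor character of the enone before the phosphonate is deprotonated in step 11.

Step 9
Reactants: 15 (R)-linalool
Product: 16 triethyl{[(3R)-3,7-dimethylocta-1,6-dien-3-yl]oxy}silane
Conditions: TESOTf, 2,6-lutidine, CH2Cl2, −78 → 0 °C
Reagents that add atoms: triethylsilyl trifluoromethanesulfonate, CC[Si](CC)(CC)OS(=O)(=O)C(F)(F)F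
Why: Silylation of the tertiary allylic alcohol protects the C13 carbinol, which would otherwise be silylated unselectively or ionised later.

Step 10
Reactants: 16 triethyl{[(3R)-3,7-dimethylocta-1,6-dien-3-yl]oxy}silane
Product: 17 (4R)-4-methyl-4-(triethylsilyloxy)hex-5-enal
Conditions: O3 (1 equiv, Sudan Red 7B end point), CH2Cl2, −78 °C; then PPh3
Reagents that add atoms: ozone, [O-][O+]=O
Why: Chemoselective ozonolysis: the electron-rich trisubstituted alkene reacts far faster than the hindered vinyl group next to the silyloxy carbon, giving the C9 aldehyde with C13 untouched.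

Step 11
Reactants: 14 ethyl (4R,5S,7E,9Z)-2-[bis(2-methylphenoxy)phosphoryl]-4,9-bis(tert-butyldimethylsilyloxy)-5-(4-methoxybenzyloxy)-6,6-dimethylundeca-7,9-dienoate; 17 (4R)-4-methyl-4-(triethylsilyloxy)hex-5-enal
Product: 18 ethyl (2Z,6R)-2-[(2R,3S,5E,7Z)-2,7-bis(tert-butyldimethylsilyloxy)-3-(4-methoxybenzyloxy)-4,4-dimethylnona-5,7-dienyl]-6-methyl-6-(triethylsilyloxy)octa-2,7-dienoate
Conditions: NaH (1.0 equiv), THF, −78 °C; then 17, −78 → 0 °C
Reagents that add atoms: none
Why: Z-selective Horner–Wadsworth–Emmons olefination: α-substituted diaryl phosphonoacetates collapse fast from the kinetic adduct and should place C11 cis to the ester, both C10 epimers of 14 converging on the same (Z)-C9=C10 enoate.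

Step 12
Reactants: 18 ethyl (2Z,6R)-2-[(2R,3S,5E,7Z)-2,7-bis(tert-butyldimethylsilyloxy)-3-(4-methoxybenzyloxy)-4,4-dimethylnona-5,7-dienyl]-6-methyl-6-(triethylsilyloxy)octa-2,7-dienoate
Product: 20 ethyl (8αH,13R)-2α-(tert-butyldimethylsilyloxy)-3α-(4-methoxybenzyloxy)-7-oxo-13-(triethylsilyloxy)labd-14-en-20-oate, via silyl enol ether cycloadduct 19 (not isolated)
Conditions: toluene (0.01 M), BHT, 135 °C, sealed tube; then Bu4NF/AcOH (1:1), THF, −20 °C
Reagents that add atoms: none
Why: Thermal, concerted but asynchronous intramolecular [4+2] cycloaddition (type 1 intramolecular Diels–Alder reaction) between the electron-rich 2-silyloxy diene C5=C6–C7(OTBS)=C8 and the ester-activated (Z)-C9=C10 alkene, with matched polarity (nucleophilic C8 to electrophilic C9, then C5–C10), after which buffered fluoride cleaves only the silyl enol ether of 19 to the C7 ketone. The closest known reaction type is the thermal cyclisation of 1,7,9-decatrienes that carry a 2-silyloxy diene and an acrylate-type dienophile to octalones. Ring A is closed by the C5–C10 bond alone, as the six-membered ring that contains the C1–C4 tether, and ring B is the new cyclohexene closed by C5–C10 together with C8–C9 in the [4+2] mode. C5 and C10 should come out trans from the chair-like transition state with the C20 ester endo and the tether exo; C9 follows from the Z geometry of the enoate by suprafacial addition (C11 cis to C20), and C8 (methyl cis to C20, lost later) from the Z enol ether. The absolute sense is relayed from C2: only one diene face lets the C2 silyloxy group sit equatorial in the forming ring A, while the other forces it into a 1,3-diaxial position against the axial C4 methyl and the C10 ester. The step therefore needs endo (trans-fusion) and facial selectivity plus intact alkene geometries, which the short tether (fixed regiochemistry), the gem-dimethyl group at C4 (Thorpe–Ingold effect), the carbonyl-endo preference and the C2/C3 substituents are expected to secure.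

Step 13
Reactants: 20 ethyl (8αH,13R)-2α-(tert-butyldimethylsilyloxy)-3α-(4-methoxybenzyloxy)-7-oxo-13-(triethylsilyloxy)labd-14-en-20-oate
Product: 21 ethyl (13R)-2α-(tert-butyldimethylsilyloxy)-3α-(4-methoxybenzyloxy)-13-(triethylsilyloxy)-7-(trifluoromethylsulfonyloxy)labda-7,14-dien-20-oate
Conditions: LiN(SiMe3)2 (0.95 equiv), THF, −78 → 23 °C; then Comins' reagent, −78 → 0 °C
Reagents that add atoms: N-(5-chloropyridin-2-yl)-1,1,1-trifluoro-N-(trifluoromethylsulfonyl)methanesulfonamide, FC(F)(F)S(=O)(=O)N(c1ccc(Cl)cn1)S(=O)(=O)C(F)(F)F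
Why: Thermodynamic enolate trapping: with a slight excess of ketone the lithium enolate should equilibrate to the more substituted C7=C8 isomer, helped by loss of the 1,3-diaxial contact between the 8β-methyl group and the C10 ester and by shielding of H-6β under the axial C4 methyl and C20, and O-triflation fixes it; the C10 ester has no α-hydrogen.

Step 14
Reactants: 21 ethyl (13R)-2α-(tert-butyldimethylsilyloxy)-3α-(4-methoxybenzyloxy)-13-(triethylsilyloxy)-7-(trifluoromethylsulfonyloxy)labda-7,14-dien-20-oate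
Product: 22 ethyl (13R)-2α-(tert-butyldimethylsilyloxy)-3α-(4-methoxybenzyloxy)-13-(triethylsilyloxy)labda-7,14-dien-20-oate
Conditions: Pd(OAc)2 (cat.), PPh3, Bu3N, HCO2H, DMF, 60 °C
Reagents that add atoms: none
Why: Palladium-catalysed formate reduction of the enol triflate (oxidative addition, decarboxylation of formate to the palladium hydride, reductive elimination) replaces the triflate by hydrogen without moving the C7=C8 double bond.

Step 15
Reactants: 22 ethyl (13R)-2α-(tert-butyldimethylsilyloxy)-3α-(4-methoxybenzyloxy)-13-(triethylsilyloxy)labda-7,14-dien-20-oate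
Product: 23 (13R)-2α-(tert-butyldimethylsilyloxy)-3α-(4-methoxybenzyloxy)-13-(triethylsilyloxy)labda-7,14-dien-20-ol
Conditions: LiAlH4, Et2O, 0 → 23 °C
Reagents that add atoms: none
Why: Hydride reduction of the hindered neopentyl ester to the C20 primary alcohol; silyl ethers, the benzylic ether and the isolated alkenes are inert.

Step 16
Reactants: 23 (13R)-2α-(tert-butyldimethylsilyloxy)-3α-(4-methoxybenzyloxy)-13-(triethylsilyloxy)labda-7,14-dien-20-ol
Product: 24 (13R)-20-acetoxy-2α-(tert-butyldimethylsilyloxy)-3α-(4-methoxybenzyloxy)-13-(triethylsilyloxy)labda-7,14-diene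
Conditions: Ac2O, pyridine, DMAP (cat.), CH2Cl2, 23 °C
Reagents that add atoms: acetic anhydride, CC(=O)OC(C)=O
Why: Nucleophile-catalysed acetylation of the only free hydroxyl installs the C20 acetate of the target.

Step 17
Reactants: 24 (13R)-20-acetoxy-2α-(tert-butyldimethylsilyloxy)-3α-(4-methoxybenzyloxy)-13-(triethylsilyloxy)labda-7,14-diene
Product: 25 (13R)-20-acetoxy-3α-(4-methoxybenzyloxy)labda-7,14-diene-2α,13-diol
Conditions: HF·pyridine, pyridine, THF, 0 → 23 °C
Reagents that add atoms: none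
Why: Buffered fluoride desilylation removes both silyl ethers (C2 and C13) without touching the acetate or ionising the tertiary allylic alcohol.

Step 18
Reactants: 25 (13R)-20-acetoxy-3α-(4-methoxybenzyloxy)labda-7,14-diene-2α,13-diol; 26 angelic acid
Product: 28 (13R)-20-acetoxy-2α-angeloyloxy-3α-(4-methoxybenzyloxy)labda-7,14-dien-13-ol, via angelic 2,4,6-trichlorobenzoic anhydride 27 (not isolated)
Conditions: 26, 2,4,6-trichlorobenzoyl chloride, Et3N, toluene, 23 °C; then 25, toluene, 75 °C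
Reagents that add atoms: 2,4,6-trichlorobenzoyl chloride, O=C(Cl)c1c(Cl)cc(Cl)cc1Cl (its aroyl group is carried only by intermediate 27)
Why: Yamaguchi-type mixed-anhydride esterification without a nucleophilic catalyst should acylate the equatorial secondary C2 hydroxyl and leave the tertiary C13 hydroxyl alone, and it avoids the Z-to-E isomerisation of the angelate that amine-catalysed acylations cause.

Step 19
Reactants: 28 (13R)-20-acetoxy-2α-angeloyloxy-3α-(4-methoxybenzyloxy)labda-7,14-dien-13-ol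
Product: 29 (13R)-20-acetoxy-2α-angeloyloxylabda-7,14-diene-3α,13-diol (target)
Conditions: DDQ, CH2Cl2/pH 7 buffer, 0 °C
Reagents that add atoms: none
Why: Oxidative cleavage of the 4-methoxybenzyl ether under neutral conditions frees the axial C3 hydroxyl without acyl migration, ester hydrolysis or ionisation at C13.

**Compound list**

1 | (R)-2,2-dimethyl-1,3-dioxolane-4-carbaldehyde ((R)-glyceraldehyde acetonide) | O=C[C@H]1COC(C)(C)O1 | starting material
2 | 3-methylbut-2-enylboronic acid pinacol ester | CC(C)=CCB1OC(C)(C)C(C)(C)O1 | starting material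
3 | 2-{(S)-1-[(R)-2,2-dimethyl-1,3-dioxolan-4-yl]-2,2-dimethylbut-3-enyloxy}-4,4,5,5-tetramethyl-1,3,2-dioxaborolane (borate ester, formed in the flask) | C=CC(C)(C)[C@H](OB1OC(C)(C)C(C)(C)O1)[C@H]2COC(C)(C)O2 | intermediate
4 | (S)-1-[(R)-2,2-dimethyl-1,3-dioxolan-4-yl]-2,2-dimethylbut-3-en-1-ol | C=CC(C)(C)[C@H](O)[C@H]1COC(C)(C)O1 | intermediate
5 | (4R)-4-[(1S)-1-(4-methoxybenzyloxy)-2,2-dimethylbut-3-enyl]-2,2-dimethyl-1,3-dioxolane | C=CC(C)(C)[C@H](OCc1ccc(OC)cc1)[C@H]2COC(C)(C)O2 | intermediate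
6 | (2R,3S)-3-(4-methoxybenzyloxy)-4,4-dimethylhex-5-ene-1,2-diol | C=CC(C)(C)[C@H](OCc1ccc(OC)cc1)[C@H](O)CO | intermediate
7 | (2R,3S)-1,2-bis(tert-butyldimethylsilyloxy)-3-(4-methoxybenzyloxy)-4,4-dimethylhex-5-ene | C=CC(C)(C)[C@H](OCc1ccc(OC)cc1)[C@H](O[Si](C)(C)C(C)(C)C)CO[Si](C)(C)C(C)(C)C | intermediate
8 | (2R,3S)-2-(tert-butyldimethylsilyloxy)-3-(4-methoxybenzyloxy)-4,4-dimethylhex-5-en-1-ol | C=CC(C)(C)[C@H](OCc1ccc(OC)cc1)[C@H](O[Si](C)(C)C(C)(C)C)CO | intermediate
9 | ethyl 2-[bis(2-methylphenoxy)phosphoryl]acetate | CCOC(=O)CP(=O)(Oc1ccccc1C)Oc1ccccc1C | starting material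
10 | (2R,3S)-2-(tert-butyldimethylsilyloxy)-3-(4-methoxybenzyloxy)-4,4-dimethylhex-5-enyl trifluoromethanesulfonate (formed in the flask) | C=CC(C)(C)[C@H](OCc1ccc(OC)cc1)[C@H](O[Si](C)(C)C(C)(C)C)COS(=O)(=O)C(F)(F)F | intermediate
11 | ethyl (4R,5S)-2-[bis(2-methylphenoxy)phosphoryl]-4-(tert-butyldimethylsilyloxy)-5-(4-methoxybenzyloxy)-6,6-dimethyloct-7-enoate (C2 epimers) | C=CC(C)(C)[C@H](OCc1ccc(OC)cc1)[C@H](O[Si](C)(C)C(C)(C)C)CC(C(=O)OCC)P(=O)(Oc1ccccc1C)Oc1ccccc1C | intermediate
12 | pent-1-en-3-one (ethyl vinyl ketone) | C=CC(=O)CC | starting material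
13 | ethyl (4R,5S,7E)-2-[bis(2-methylphenoxy)phosphoryl]-4-(tert-butyldimethylsilyloxy)-5-(4-methoxybenzyloxy)-6,6-dimethyl-9-oxoundec-7-enoate | CCC(=O)/C=C/C(C)(C)[C@H](OCc1ccc(OC)cc1)[C@H](O[Si](C)(C)C(C)(C)C)CC(C(=O)OCC)P(=O)(Oc1ccccc1C)Oc1ccccc1C | intermediate
14 | ethyl (4R,5S,7E,9Z)-2-[bis(2-methylphenoxy)phosphoryl]-4,9-bis(tert-butyldimethylsilyloxy)-5-(4-methoxybenzyloxy)-6,6-dimethylundeca-7,9-dienoate | C/C=C(\O[Si](C)(C)C(C)(C)C)/C=C/C(C)(C)[C@H](OCc1ccc(OC)cc1)[C@H](O[Si](C)(C)C(C)(C)C)CC(C(=O)OCC)P(=O)(Oc1ccccc1C)Oc1ccccc1C | intermediate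
15 | (R)-linalool, (3R)-3,7-dimethylocta-1,6-dien-3-ol | C=C[C@](C)(O)CCC=C(C)C | starting material
16 | triethyl{[(3R)-3,7-dimethylocta-1,6-dien-3-yl]oxy}silane | C=C[C@](C)(O[Si](CC)(CC)CC)CCC=C(C)C | intermediate
17 | (4R)-4-methyl-4-(triethylsilyloxy)hex-5-enal | C=C[C@](C)(O[Si](CC)(CC)CC)CCC=O | intermediate
18 | ethyl (2Z,6R)-2-[(2R,3S,5E,7Z)-2,7-bis(tert-butyldimethylsilyloxy)-3-(4-methoxybenzyloxy)-4,4-dimethylnona-5,7-dienyl]-6-methyl-6-(triethylsilyloxy)octa-2,7-dienoate | C/C=C(\O[Si](C)(C)C(C)(C)C)/C=C/C(C)(C)[C@H](OCc1ccc(OC)cc1)[C@H](O[Si](C)(C)C(C)(C)C)C/C(C(=O)OCC)=C/CC[C@@](C)(O[Si](CC)(CC)CC)C=C | intermediate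
19 | ethyl (8αH,13R)-2α,7-bis(tert-butyldimethylsilyloxy)-3α-(4-methoxybenzyloxy)-13-(triethylsilyloxy)labda-6,14-dien-20-oate (5α-H, 9β side chain; formed in the flask) | C=C[C@](C)(O[Si](CC)(CC)CC)CC[C@H]1[C@@H](C)C(O[Si](C)(C)C(C)(C)C)=C[C@H]2C(C)(C)[C@H](OCc3ccc(OC)cc3)[C@H](O[Si](C)(C)C(C)(C)C)C[C@]12C(=O)OCC | intermediate
20 | ethyl (8αH,13R)-2α-(tert-butyldimethylsilyloxy)-3α-(4-methoxybenzyloxy)-7-oxo-13-(triethylsilyloxy)labd-14-en-20-oate | C=C[C@](C)(O[Si](CC)(CC)CC)CC[C@H]1[C@@H](C)C(=O)C[C@H]2C(C)(C)[C@H](OCc3ccc(OC)cc3)[C@H](O[Si](C)(C)C(C)(C)C)C[C@]12C(=O)OCC | intermediate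
21 | ethyl (13R)-2α-(tert-butyldimethylsilyloxy)-3α-(4-methoxybenzyloxy)-13-(triethylsilyloxy)-7-(trifluoromethylsulfonyloxy)labda-7,14-dien-20-oate | C=C[C@](C)(O[Si](CC)(CC)CC)CC[C@H]1C(C)=C(OS(=O)(=O)C(F)(F)F)C[C@H]2C(C)(C)[C@H](OCc3ccc(OC)cc3)[C@H](O[Si](C)(C)C(C)(C)C)C[C@]12C(=O)OCC | intermediate
22 | ethyl (13R)-2α-(tert-butyldimethylsilyloxy)-3α-(4-methoxybenzyloxy)-13-(triethylsilyloxy)labda-7,14-dien-20-oate | C=C[C@](C)(O[Si](CC)(CC)CC)CC[C@H]1C(C)=CC[C@H]2C(C)(C)[C@H](OCc3ccc(OC)cc3)[C@H](O[Si](C)(C)C(C)(C)C)C[C@]12C(=O)OCC | intermediate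
23 | (13R)-2α-(tert-butyldimethylsilyloxy)-3α-(4-methoxybenzyloxy)-13-(triethylsilyloxy)labda-7,14-dien-20-ol | C=C[C@](C)(O[Si](CC)(CC)CC)CC[C@H]1C(C)=CC[C@H]2C(C)(C)[C@H](OCc3ccc(OC)cc3)[C@H](O[Si](C)(C)C(C)(C)C)C[C@]12CO | intermediate
24 | (13R)-20-acetoxy-2α-(tert-butyldimethylsilyloxy)-3α-(4-methoxybenzyloxy)-13-(triethylsilyloxy)labda-7,14-diene | C=C[C@](C)(O[Si](CC)(CC)CC)CC[C@H]1C(C)=CC[C@H]2C(C)(C)[C@H](OCc3ccc(OC)cc3)[C@H](O[Si](C)(C)C(C)(C)C)C[C@]12COC(C)=O | intermediate
25 | (13R)-20-acetoxy-3α-(4-methoxybenzyloxy)labda-7,14-diene-2α,13-diol | C=C[C@](C)(O)CC[C@H]1C(C)=CC[C@H]2C(C)(C)[C@H](OCc3ccc(OC)cc3)[C@H](O)C[C@]12COC(C)=O | intermediate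
26 | angelic acid, (Z)-2-methylbut-2-enoic acid | C/C=C(/C)C(=O)O | starting material
27 | (Z)-2-methylbut-2-enoic 2,4,6-trichlorobenzoic anhydride (formed in the flask) | C/C=C(/C)C(=O)OC(=O)c1c(Cl)cc(Cl)cc1Cl | intermediate
28 | (13R)-20-acetoxy-2α-angeloyloxy-3α-(4-methoxybenzyloxy)labda-7,14-dien-13-ol | C=C[C@](C)(O)CC[C@H]1C(C)=CC[C@H]2C(C)(C)[C@H](OCc3ccc(OC)cc3)[C@H](OC(=O)/C(C)=C\C)C[C@]12COC(C)=O | intermediate
29 | (13R)-20-acetoxy-2α-angeloyloxylabda-7,14-diene-3α,13-diol (CNP0171655.1) | C=C[C@](C)(O)CC[C@H]1C(C)=CC[C@H]2C(C)(C)[C@H](O)[C@H](OC(=O)/C(C)=C\C)C[C@]12COC(C)=O | target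

**Step count and risks**

Total step count: 19. Longest linear sequence: 17 steps (steps 1–8 and 11–19, from compound 1); the side-chain aldehyde takes 2 steps (9 and 10).

Three steps most likely to fail:

Step 12. The cycloaddition may be too slow at the congested C5–C10 bond, or the ester-endo preference may erode and give cis-fused material. The fallback sets out from 18 and comes back at 20, and it replaces the ester by an aldehyde dienophile that responds to a Lewis acid. Reduction with i-Bu2AlH (CH2Cl2, −78 °C) should give the (Z)-allylic alcohol F1, and MnO2 should give the (Z)-enal F2. Me2AlCl (CH2Cl2, −78 → −30 °C) should then promote the intramolecular Diels–Alder reaction of the aluminium-complexed enal under strong carbonyl-endo control to the aldehyde cycloadduct F3. Buffered Bu4NF cleaves its silyl enol ether to the keto aldehyde F4. Pinnick oxidation (NaClO2, NaH2PO4, 2-methylbut-2-ene) gives the keto acid F5, and ethylation (EtI, KHCO3, DMF) returns to 20.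

Step 13. Enolate equilibration may be incomplete, so that triflation occurs toward C6 and the alkene ends up in the wrong position. The fallback sets out from 20 and comes back at 22, and it replaces enolate chemistry by reduction and anti elimination. Base equilibration (DBU, toluene) should give the 8α-methyl ketone F6. Reduction with LiBH(s-Bu)3 from the equatorial direction should give the axial 7α-alcohol F7. POCl3/pyridine should then eliminate in the anti sense toward C8, because H-8β is the more substituted and less shielded of the two antiperiplanar hydrogens (H-6β lies under the axial C4 methyl and C20), giving 22 directly.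

Step 7. The catalyst may fail to engage the neopentyl vinyl group next to the quaternary C4, leaving only self-metathesis of the enone partner. The fallback sets out from 11 and comes back at 13, and it replaces metathesis by cleavage and olefination. Oxidative cleavage (OsO4 cat., NaIO4, 2,6-lutidine, dioxane/H2O) should give the aldehyde F8. A base-free Wittig reaction with the stabilised ylide 1-(triphenylphosphoranylidene)butan-2-one (toluene, 80 °C), under which the phosphonoacetate is not deprotonated, should then give the E-enone 13.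

Further compounds
F1 | step 12 | (2Z,6R)-2-[(2R,3S,5E,7Z)-2,7-bis(tert-butyldimethylsilyloxy)-3-(4-methoxybenzyloxy)-4,4-dimethylnona-5,7-dienyl]-6-methyl-6-(triethylsilyloxy)octa-2,7-dien-1-ol | C/C=C(\O[Si](C)(C)C(C)(C)C)/C=C/C(C)(C)[C@H](OCc1ccc(OC)cc1)[C@H](O[Si](C)(C)C(C)(C)C)C/C(CO)=C/CC[C@@](C)(O[Si](CC)(CC)CC)C=C
F2 | step 12 | (2Z,6R)-2-[(2R,3S,5E,7Z)-2,7-bis(tert-butyldimethylsilyloxy)-3-(4-methoxybenzyloxy)-4,4-dimethylnona-5,7-dienyl]-6-methyl-6-(triethylsilyloxy)octa-2,7-dienal | C/C=C(\O[Si](C)(C)C(C)(C)C)/C=C/C(C)(C)[C@H](OCc1ccc(OC)cc1)[C@H](O[Si](C)(C)C(C)(C)C)C/C(C=O)=C/CC[C@@](C)(O[Si](CC)(CC)CC)C=C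
F3 | step 12 | (8αH,13R)-2α,7-bis(tert-butyldimethylsilyloxy)-3α-(4-methoxybenzyloxy)-13-(triethylsilyloxy)labda-6,14-dien-20-al | C=C[C@](C)(O[Si](CC)(CC)CC)CC[C@H]1[C@@H](C)C(O[Si](C)(C)C(C)(C)C)=C[C@H]2C(C)(C)[C@H](OCc3ccc(OC)cc3)[C@H](O[Si](C)(C)C(C)(C)C)C[C@]12C=O
F4 | step 12 | (8αH,13R)-2α-(tert-butyldimethylsilyloxy)-3α-(4-methoxybenzyloxy)-7-oxo-13-(triethylsilyloxy)labd-14-en-20-al | C=C[C@](C)(O[Si](CC)(CC)CC)CC[C@H]1[C@@H](C)C(=O)C[C@H]2C(C)(C)[C@H](OCc3ccc(OC)cc3)[C@H](O[Si](C)(C)C(C)(C)C)C[C@]12C=O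
F5 | step 12 | (8αH,13R)-2α-(tert-butyldimethylsilyloxy)-3α-(4-methoxybenzyloxy)-7-oxo-13-(triethylsilyloxy)labd-14-en-20-oic acid | C=C[C@](C)(O[Si](CC)(CC)CC)CC[C@H]1[C@@H](C)C(=O)C[C@H]2C(C)(C)[C@H](OCc3ccc(OC)cc3)[C@H](O[Si](C)(C)C(C)(C)C)C[C@]12C(=O)O
F6 | step 13 | ethyl (8βH,13R)-2α-(tert-butyldimethylsilyloxy)-3α-(4-methoxybenzyloxy)-7-oxo-13-(triethylsilyloxy)labd-14-en-20-oate (8α-methyl epimer of 20) | C=C[C@](C)(O[Si](CC)(CC)CC)CC[C@H]1[C@H](C)C(=O)C[C@H]2C(C)(C)[C@H](OCc3ccc(OC)cc3)[C@H](O[Si](C)(C)C(C)(C)C)C[C@]12C(=O)OCC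
F7 | step 13 | ethyl (8βH,13R)-2α-(tert-butyldimethylsilyloxy)-7α-hydroxy-3α-(4-methoxybenzyloxy)-13-(triethylsilyloxy)labd-14-en-20-oate | C=C[C@](C)(O[Si](CC)(CC)CC)CC[C@H]1[C@H](C)[C@H](O)C[C@H]2C(C)(C)[C@H](OCc3ccc(OC)cc3)[C@H](O[Si](C)(C)C(C)(C)C)C[C@]12C(=O)OCC
F8 | step 7 | ethyl (4R,5S)-2-[bis(2-methylphenoxy)phosphoryl]-4-(tert-butyldimethylsilyloxy)-5-(4-methoxybenzyloxy)-6,6-dimethyl-7-oxoheptanoate | O=CC(C)(C)[C@H](OCc1ccc(OC)cc1)[C@H](O[Si](C)(C)C(C)(C)C)CC(C(=O)OCC)P(=O)(Oc1ccccc1C)Oc1ccccc1C
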